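## Retrosynthetic overview
- Last bond: C4–C3' by acid-promoted Friedel–Crafts alkylation of the symmetric 2',6'-dihydroxy-4'-methoxychalcone with a (2R)-flavan-4-ol; C2 directs C4 to the 2,4-trans isomer.
- Flavan-4-ol ← (R)-flavanone ← Pd/PyOx asymmetric conjugate addition of PhB(OH)2 to 7-hydroxy-5,8-dimethoxychromone (sets C2).
- Chromone ← 2,4-dihydroxy-3,6-dimethoxyacetophenone ← symmetric 2,5-dimethoxyresorcinol ← 2,6-dibromo-4-methoxyphenol.
- Chalcone ← 2,6-dihydroxy-4-methoxyacetophenone + benzaldehyde (Claisen–Schmidt).
- Ring order: aromatic rings are bought; the only ring formed is the pyranone (chromone stage); no protecting groups.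

Assumption: CIP analysis of the given SMILES gives (2R,4R), i.e. 2-phenyl and 4-aryl trans; 2,6-dibromo-4-methoxyphenol and 2,6-dihydroxy-4-methoxyacetophenone are taken as catalogue chemicals.

## Route

**Step 1**
Reactants: 1, 2,6-dibromo-4-methoxyphenol
Product: 2, 1,3-dibromo-2,5-dimethoxybenzene
Conditions: MeI, K2CO3, DMF, rt
Reagents that add atoms: iodomethane, CI
Why: Williamson O-methylation of an acidic di-ortho-bromophenol; nothing else in the molecule reacts.

**Step 2**
Reactants: 2, 1,3-dibromo-2,5-dimethoxybenzene
Product: 3, 2,5-dimethoxybenzene-1,3-diol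
Conditions: Pd2(dba)3 (2 mol%), t-BuXPhos (8 mol%), KOH (8 equiv), 1,4-dioxane/H2O 1:1, 100 °C, Ar; then aq. HCl
Reagents that add atoms: potassium hydroxide, [K+].[OH-] (water, O, as co-solvent)
Why: Buchwald Pd-catalysed hydroxylation of both aryl bromides; the product is symmetric, so the tetra-oxygenation pattern (OMe at C2 and C5, OH at C1 and C3) is fixed without any regiochemical question.

**Step 3**
Reactants: 3, 2,5-dimethoxybenzene-1,3-diol
Product: 4, 1-(2,4-dihydroxy-3,6-dimethoxyphenyl)ethan-1-one
Conditions: AcOH (1.2 equiv), BF3·OEt2, 80 °C; then aq. NaOAc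
Reagents that add atoms: acetic acid, CC(=O)O
Why: BF3-mediated Friedel–Crafts C-acylation; C4 and C6 are equivalent and are the only free positions (ortho to one OH, para to the other), and the first acyl group deactivates the ring against a second.

**Step 4**
Reactants: 4, 1-(2,4-dihydroxy-3,6-dimethoxyphenyl)ethan-1-one
Product: 5, 7-hydroxy-5,8-dimethoxy-4H-chromen-4-one
Conditions: t-BuOCH(NMe2)2 (3 equiv), toluene, 80 °C; then conc. HCl, MeOH, 60 °C (telescoped)
Reagents that add atoms: Bredereck's reagent (tert-butoxybis(dimethylamino)methane), CC(C)(C)OC(N(C)C)N(C)C (supplies C2)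
Why: Enaminone formation at the acetyl CH3, then acid-promoted addition–elimination by the only ortho OH closes the pyranone; Bredereck's reagent is used instead of DMF-DMA so the free 4-OH is not O-methylated.

**Step 5**
Reactants: 5, 7-hydroxy-5,8-dimethoxy-4H-chromen-4-one; 6, phenylboronic acid
Product: 7, (2R)-7-hydroxy-5,8-dimethoxy-2-phenylchroman-4-one
Conditions: PhB(OH)2 (2 equiv), Pd(OCOCF3)2 (5 mol%), (S)-t-BuPyOx (6 mol%), NH4PF6 (30 mol%), H2O (5 equiv), ClCH2CH2Cl, 60 °C; recrystallise to upgrade ee
Reagents that add atoms: phenylboronic acid (compound 6), OB(O)c1ccccc1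
Why: Pd(II)/PyOx-catalysed asymmetric conjugate addition of an arylboronic acid to a chromone; the (S)-ligand controls the face of aryl-Pd insertion and gives the 2R flavanone (same facial sense as its (R)-3-arylcyclohexanone products), under base-free conditions that tolerate the phenol.

**Step 6**
Reactants: 7, (2R)-7-hydroxy-5,8-dimethoxy-2-phenylchroman-4-one
Product: 8, (2R,4R)-7-hydroxy-5,8-dimethoxy-2-phenylchroman-4-ol (2,4-cis)
Conditions: NaBH4 (3 equiv), THF/MeOH, 0 °C; pH 7 buffer work-up; used crude
Reagents that add atoms: none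
Why: Borohydride reduction with axial hydride delivery anti to the equatorial 2-phenyl gives the cis alcohol; the C4 configuration is irrelevant because it is ionised in Step 8, and 0 °C avoids retro-oxa-Michael racemisation at C2.

**Step 7**
Reactants: 9, 1-(2,6-dihydroxy-4-methoxyphenyl)ethan-1-one; 10, benzaldehyde
Product: 11, (E)-1-(2,6-dihydroxy-4-methoxyphenyl)-3-phenylprop-2-en-1-one
Conditions: 50% aq. KOH, EtOH, 0 °C → rt, 48 h, dark; pour onto ice/1 M HCl (pH 4–5), filter cold
Reagents that add atoms: benzaldehyde (compound 10), O=Cc1ccccc1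
Why: Claisen–Schmidt aldol condensation with E1cB dehydration gives the E-enone; the chalcone is stable as its phenoxide, and cold acidification avoids oxa-Michael closure to the flavanone.

**Step 8**
Reactants: 8, (2R,4R)-7-hydroxy-5,8-dimethoxy-2-phenylchroman-4-ol; 11, (E)-2',6'-dihydroxy-4'-methoxychalcone (3 equiv, excess recovered)
Product: 12, the (2R,4R) 2,4-trans 4-arylflavan
Conditions: p-TsOH·H2O (20 mol%), 1,4-dioxane/CH2Cl2, 0 °C → rt, 8 added slowly to 11; NaHCO3 quench
Reagents that add atoms: none (water is lost)
Why: SN1 Friedel–Crafts alkylation in which acid ionises the 4-OH to the 5,7,8-trioxygenated flavan-4-yl cation, which is trapped by the equivalent C3'/C5' positions of the acylphloroglucinol ring; pseudo-axial attack anti to the equatorial 2-phenyl gives the 2,4-trans (4R) product, the reversible C–C bond formation favours the same isomer, and C2 is untouched.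

## Compound list
1 | 2,6-dibromo-4-methoxyphenol | COc1cc(Br)c(O)c(Br)c1 | starting material
2 | 1,3-dibromo-2,5-dimethoxybenzene | COc1cc(Br)c(OC)c(Br)c1 | intermediate
3 | 2,5-dimethoxybenzene-1,3-diol | COc1cc(O)c(OC)c(O)c1 | intermediate
4 | 1-(2,4-dihydroxy-3,6-dimethoxyphenyl)ethan-1-one | CC(=O)c1c(O)c(OC)c(O)cc1OC | intermediate
5 | 7-hydroxy-5,8-dimethoxy-4H-chromen-4-one | COc1cc(O)c(OC)c2occc(=O)c12 | intermediate
6 | phenylboronic acid | OB(O)c1ccccc1 | starting material
7 | (2R)-7-hydroxy-5,8-dimethoxy-2-phenylchroman-4-one | COc1cc(O)c(OC)c2O[C@@H](c3ccccc3)CC(=O)c12 | intermediate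
8 | (2R,4R)-7-hydroxy-5,8-dimethoxy-2-phenylchroman-4-ol | COc1cc(O)c(OC)c2O[C@@H](c3ccccc3)C[C@@H](O)c12 | intermediate
9 | 1-(2,6-dihydroxy-4-methoxyphenyl)ethan-1-one | CC(=O)c1c(O)cc(OC)cc1O | starting material
10 | benzaldehyde | O=Cc1ccccc1 | starting material
11 | (E)-1-(2,6-dihydroxy-4-methoxyphenyl)-3-phenylprop-2-en-1-one | COc1cc(O)c(C(=O)/C=C/c2ccccc2)c(O)c1 | intermediate
12 | target | COc1cc(O)c(C(=O)/C=C/c2ccccc2)c(O)c1[C@H]1C[C@H](c2ccccc2)Oc2c(OC)c(O)cc(OC)c21 | target

## Summary
Total steps: 8. Longest linear sequence: 7 (Steps 1–6, then 8).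

Three steps most likely to fail:
1. **Step 8 (Friedel–Crafts coupling).** Risks are self-condensation of 8 through its own C6, bis-alkylation of 11, and a cis/trans mixture. Fallback: form the C4–aryl bond before the enone exists by coupling 8 with acetophenone 9, then MOM-protect the phenols, do the Claisen–Schmidt condensation with benzaldehyde, and remove MOM with acid.
2. **Step 5 (asymmetric conjugate addition).** The chromone is electron-rich, has a peri 5-OMe and a free phenol, so conversion or ee may be poor. Fallback: make the racemic flavanone from 4 and benzaldehyde (Claisen–Schmidt, then NaOAc cyclisation) and resolve it by asymmetric transfer hydrogenation with RuCl(p-cymene)[(R,R)-TsDPEN], HCO2H/Et3N, which reduces only the 2R enantiomer and gives 8 directly.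
3. **Step 7 (chalcone from the unprotected dihydroxyacetophenone).** The dianion condenses sluggishly and the product can close to the flavanone on work-up. Fallback: prepare 11 by base-mediated ring-opening (KOH, aq. EtOH, then cold acidification) of commercial pinostrobin (5-hydroxy-7-methoxyflavanone), whose stereocentre is destroyed in the process.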